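## Retrosynthetic overview

1. Target ⇐ one-pot hydrogenation of a penta-O-benzyl 4-aryl-2H-chromene: H2 adds to C3=C4 anti to the C2 aryl group (sets C4, 2,4-cis) and all benzyl ethers are cleaved.
2. 4-Aryl-2H-chromene ⇐ Weinreb acylation of an aryllithium (lauroyl group); before that, 1,2-addition of a brominated tris(benzyloxy)phenylcerium to the (R)-flavanone and dehydration (C4–aryl bond).
3. (R)-Flavanone ⇐ kinetic resolution of the racemic flavanone by asymmetric transfer hydrogenation ⇐ oxa-Michael ring closure of the 2'-hydroxychalcone.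
4. Chalcone ⇐ crossed aldol (Claisen–Schmidt) condensation of the ring A acetophenone with the ring B benzaldehyde: the key C2–C3 bond, uniting the two fragments.
5. Rings A, B and the phloroglucinol ring are bought as arenes; the only ring built is the pyran ring C (step 3).

Assumption: 1,3,5-tris(benzyloxy)benzene is taken as a bought catalogue compound; the target descriptors (2R,4R) correspond to the 2,4-cis flavan.

## Route

Step 1
Reactants: 1 1-(2,4-dihydroxyphenyl)ethanone
Product: 2 1-[4-(benzyloxy)-2-hydroxyphenyl]ethanone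
Conditions: BnBr (1.05 equiv), K2CO3, acetone, reflux
Reagents that add atoms: benzyl bromide, BrCc1ccccc1
Why: Williamson ether synthesis; the 2-OH is tied up in a hydrogen bond to the acetyl C=O and is far less nucleophilic, so only the 4-OH is benzylated.

Step 2
Reactants: 2 1-[4-(benzyloxy)-2-hydroxyphenyl]ethanone, 3 4-(benzyloxy)benzaldehyde
Product: 5 (E)-1-[4-(benzyloxy)-2-hydroxyphenyl]-3-[4-(benzyloxy)phenyl]prop-2-en-1-one, via aldol adduct 4 (not isolated)
Conditions: KOH (50% aq.), EtOH, rt, 24–48 h; then cold 1 M HCl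
Reagents that add atoms: none
Why: Claisen–Schmidt crossed aldol condensation: the enolate of methyl ketone 2 adds to the non-enolisable aldehyde 3, forming the C2–C3 bond of the future flavan and joining the ring A and ring B fragments, and aldol 4 loses water by E1cB to the conjugated E-enone, so no stereocentre has to be controlled here.

Step 3
Reactants: 5 (E)-1-[4-(benzyloxy)-2-hydroxyphenyl]-3-[4-(benzyloxy)phenyl]prop-2-en-1-one
Product: 6 rac-7-(benzyloxy)-2-[4-(benzyloxy)phenyl]-2,3-dihydro-4H-chromen-4-one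
Conditions: NaOAc, EtOH/H2O, reflux; crystallise, recycle unreacted 5
Reagents that add atoms: none
Why: Intramolecular oxa-Michael addition (6-endo-trig) of the 2'-phenoxide to the enone closes ring C under equilibrium conditions, giving C2 as the racemate.

Step 4
Reactants: 6 rac-7-(benzyloxy)-2-[4-(benzyloxy)phenyl]-2,3-dihydro-4H-chromen-4-one
Product: 7 (2R)-7-(benzyloxy)-2-[4-(benzyloxy)phenyl]-2,3-dihydro-4H-chromen-4-one
Conditions: RuCl(p-cymene)[(S,S)-TsDPEN] (2 mol %), HCO2H/Et3N (5:2), EtOAc, 30 °C, to ca. 55% conversion; chromatography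
Reagents that add atoms: none
Why: Noyori–Ikariya asymmetric transfer hydrogenation run as a kinetic resolution: the (S,S)-catalyst makes (4S)-carbinols and is matched only with the (2S)-ketone (axial hydride, cis-alcohol), so the slow-reacting (2R)-ketone is recovered in high ee once conversion passes one half.

Step 5
Reactants: 8 1,3,5-tris(benzyloxy)benzene
Product: 9 1,3,5-tris(benzyloxy)-2,4-dibromobenzene
Conditions: NBS (2.05 equiv), CH2Cl2, 0 °C → rt, dark
Reagents that add atoms: N-bromosuccinimide, O=C1CCC(=O)N1Br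
Why: Electrophilic aromatic bromination of the trialkoxybenzene ring stops cleanly at the dibromide because each bromine deactivates and crowds the ring.

Step 6
Reactants: 9 1,3,5-tris(benzyloxy)-2,4-dibromobenzene, 7 (2R)-7-(benzyloxy)-2-[4-(benzyloxy)phenyl]-2,3-dihydro-4H-chromen-4-one
Product: 12 (2R)-7-(benzyloxy)-2-[4-(benzyloxy)phenyl]-4-[2,4,6-tris(benzyloxy)-3-bromophenyl]-3,4-dihydro-2H-chromen-4-ol (both C4 epimers), via aryllithium 10 (not isolated), via arylcerium dichloride 11 (not isolated)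
Conditions: 9 (1.5 equiv), n-BuLi (1.45 equiv), THF, –78 °C; CeCl3 (anhydrous), –78 °C; then 7, –78 → –30 °C; H2O
Reagents that add atoms: none
Why: Bromine–lithium exchange on one of two equivalent bromides, transmetalation to the weakly basic organocerium and Imamoto-type 1,2-addition to the ketone avoid the enolisation and E1cB ring opening a bare aryllithium would cause; C2 is untouched and the C4 carbinol configuration is irrelevant because it is erased in step 7.

Step 7
Reactants: 12 (2R)-7-(benzyloxy)-2-[4-(benzyloxy)phenyl]-4-[2,4,6-tris(benzyloxy)-3-bromophenyl]-3,4-dihydro-2H-chromen-4-ol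
Product: 13 (2R)-7-(benzyloxy)-2-[4-(benzyloxy)phenyl]-4-[2,4,6-tris(benzyloxy)-3-bromophenyl]-2H-chromene
Conditions: Burgess reagent (methyl N-(triethylammoniosulfonyl)carbamate, 2 equiv), THF, 50 °C, dark
Reagents that add atoms: none
Why: Burgess dehydration of the tertiary bis-benzylic alcohol (sulfamate ester, syn-elimination toward C3, the only β-hydrogen site) works without acid, so the acid-labile allylic C2–O bond and the C2 centre are preserved.

Step 8
Reactants: 14 dodecanoyl chloride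
Product: 15 N-methoxy-N-methyldodecanamide
Conditions: MeNHOMe·HCl, K2CO3, EtOAc/H2O, 0 °C → rt
Reagents that add atoms: N,O-dimethylhydroxylamine hydrochloride, Cl.CNOC
Why: Schotten–Baumann N-acylation gives the Weinreb amide quantitatively.

Step 9
Reactants: 13 (2R)-7-(benzyloxy)-2-[4-(benzyloxy)phenyl]-4-[2,4,6-tris(benzyloxy)-3-bromophenyl]-2H-chromene, 15 N-methoxy-N-methyldodecanamide
Product: 17 1-{2,4,6-tris(benzyloxy)-3-[(2R)-7-(benzyloxy)-2-[4-(benzyloxy)phenyl]-2H-chromen-4-yl]phenyl}dodecan-1-one, via aryllithium 16 (not isolated)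
Conditions: n-BuLi (1.05 equiv), THF, –78 °C, 10 min; 15 (1.5 equiv), –78 → –20 °C; then H2O
Reagents that add atoms: none
Why: Bromine–lithium exchange at –78 °C is faster than deprotonation at C2, and the Weinreb ketone synthesis stops at the chelated tetrahedral adduct, so the ketone appears only on quench and is not over-added.

Step 10
Reactants: 17 1-{2,4,6-tris(benzyloxy)-3-[(2R)-7-(benzyloxy)-2-[4-(benzyloxy)phenyl]-2H-chromen-4-yl]phenyl}dodecan-1-one
Product: 18 1-{2,4,6-trihydroxy-3-[(2R,4R)-7-hydroxy-2-(4-hydroxyphenyl)-3,4-dihydro-2H-chromen-4-yl]phenyl}dodecan-1-one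
Conditions: H2 (3 bar), Pd/C (10 wt %), EtOAc/MeOH, rt; monitor, stop at full debenzylation
Reagents that add atoms: none
Why: Heterogeneous catalytic hydrogenation with concurrent O-benzyl hydrogenolysis: H2 adds to C3=C4 from the face opposite the C2 aryl group, so H-4 is cis to H-2 and the new centre is 4R (2,4-cis), while the hindered, hydrogen-bonded acyl ketone is not reduced under these mild conditions.

## Compound list

1 | 1-(2,4-dihydroxyphenyl)ethanone | CC(=O)c1ccc(O)cc1O | starting material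
2 | 1-[4-(benzyloxy)-2-hydroxyphenyl]ethanone | CC(=O)c1ccc(OCc2ccccc2)cc1O | intermediate
3 | 4-(benzyloxy)benzaldehyde | O=Cc1ccc(OCc2ccccc2)cc1 | starting material
4 | rac-1-[4-(benzyloxy)-2-hydroxyphenyl]-3-[4-(benzyloxy)phenyl]-3-hydroxypropan-1-one (aldol adduct) | O=C(CC(O)c1ccc(OCc2ccccc2)cc1)c1ccc(OCc2ccccc2)cc1O | intermediate (not isolated)
5 | (E)-1-[4-(benzyloxy)-2-hydroxyphenyl]-3-[4-(benzyloxy)phenyl]prop-2-en-1-one | O=C(/C=C/c1ccc(OCc2ccccc2)cc1)c1ccc(OCc2ccccc2)cc1O | intermediate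
6 | rac-7-(benzyloxy)-2-[4-(benzyloxy)phenyl]-2,3-dihydro-4H-chromen-4-one | O=C1CC(c2ccc(OCc3ccccc3)cc2)Oc2cc(OCc3ccccc3)ccc21 | intermediate
7 | (2R)-7-(benzyloxy)-2-[4-(benzyloxy)phenyl]-2,3-dihydro-4H-chromen-4-one | O=C1C[C@H](c2ccc(OCc3ccccc3)cc2)Oc2cc(OCc3ccccc3)ccc21 | intermediate
8 | 1,3,5-tris(benzyloxy)benzene | c1ccc(COc2cc(OCc3ccccc3)cc(OCc3ccccc3)c2)cc1 | starting material
9 | 1,3,5-tris(benzyloxy)-2,4-dibromobenzene | Brc1c(OCc2ccccc2)cc(OCc2ccccc2)c(Br)c1OCc1ccccc1 | intermediate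
10 | [2,4,6-tris(benzyloxy)-3-bromophenyl]lithium | [Li]c1c(OCc2ccccc2)cc(OCc2ccccc2)c(Br)c1OCc1ccccc1 | intermediate (not isolated)
11 | [2,4,6-tris(benzyloxy)-3-bromophenyl]cerium dichloride | Cl[Ce](Cl)c1c(OCc2ccccc2)cc(OCc2ccccc2)c(Br)c1OCc1ccccc1 | intermediate (not isolated)
12 | (2R)-7-(benzyloxy)-2-[4-(benzyloxy)phenyl]-4-[2,4,6-tris(benzyloxy)-3-bromophenyl]-3,4-dihydro-2H-chromen-4-ol, both C4 epimers | OC1(c2c(OCc3ccccc3)cc(OCc3ccccc3)c(Br)c2OCc2ccccc2)C[C@H](c2ccc(OCc3ccccc3)cc2)Oc2cc(OCc3ccccc3)ccc21 | intermediate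
13 | (2R)-7-(benzyloxy)-2-[4-(benzyloxy)phenyl]-4-[2,4,6-tris(benzyloxy)-3-bromophenyl]-2H-chromene | Brc1c(OCc2ccccc2)cc(OCc2ccccc2)c(C2=C[C@H](c3ccc(OCc4ccccc4)cc3)Oc3cc(OCc4ccccc4)ccc32)c1OCc1ccccc1 | intermediate
14 | dodecanoyl chloride | CCCCCCCCCCCC(=O)Cl | starting material
15 | N-methoxy-N-methyldodecanamide | CCCCCCCCCCCC(=O)N(C)OC | intermediate
16 | {2,4,6-tris(benzyloxy)-3-[(2R)-7-(benzyloxy)-2-[4-(benzyloxy)phenyl]-2H-chromen-4-yl]phenyl}lithium | [Li]c1c(OCc2ccccc2)cc(OCc2ccccc2)c(C2=C[C@H](c3ccc(OCc4ccccc4)cc3)Oc3cc(OCc4ccccc4)ccc32)c1OCc1ccccc1 | intermediate (not isolated)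
17 | 1-{2,4,6-tris(benzyloxy)-3-[(2R)-7-(benzyloxy)-2-[4-(benzyloxy)phenyl]-2H-chromen-4-yl]phenyl}dodecan-1-one | CCCCCCCCCCCC(=O)c1c(OCc2ccccc2)cc(OCc2ccccc2)c(C2=C[C@H](c3ccc(OCc4ccccc4)cc3)Oc3cc(OCc4ccccc4)ccc32)c1OCc1ccccc1 | intermediate
18 | 1-{2,4,6-trihydroxy-3-[(2R,4R)-7-hydroxy-2-(4-hydroxyphenyl)-3,4-dihydro-2H-chromen-4-yl]phenyl}dodecan-1-one | CCCCCCCCCCCC(=O)c1c(O)cc(O)c([C@@H]2C[C@H](c3ccc(O)cc3)Oc3cc(O)ccc32)c1O | target

## Step count and risks

Total steps: 10. Longest linear sequence: 8 steps (steps 1, 2, 3, 4, 6, 7, 9, 10; steps 5 and 8 are side branches).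

**Step 4 (kinetic resolution).** The selectivity factor may be too low for this 7,4'-dialkoxy flavanone, or conversion may be hard to hold near 55%. The fallback sets out from 2 and comes back at 7. Ketone 2 is heated with N,N-dimethylformamide dimethyl acetal (toluene, 100 °C) to the enaminone (E)-1-[4-(benzyloxy)-2-hydroxyphenyl]-3-(dimethylamino)prop-2-en-1-one F1. Acid (HCl, CH2Cl2, rt) closes this to 7-(benzyloxy)-4H-chromen-4-one F2. Asymmetric conjugate arylation of F2 with 4-(benzyloxy)phenylboronic acid (Pd(OCOCF3)2, (S)-t-BuPyOx, NH4PF6, H2O, ClCH2CH2Cl, 60 °C) then gives 7 directly. The ligand enantiomer is chosen by analogy with cyclic enones, and the sign is checked by chiral HPLC against 7 from step 4.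

**Step 6 (arylcerium addition).** The very hindered nucleophile 11 may fail to add to the deactivated, enolisable ketone 7, or may open the pyranone. The fallback sets out from 7 and comes back at 13, replacing steps 6 and 7. Ketone 7 is converted without enolate formation (Tf2O, 2,6-di-tert-butyl-4-methylpyridine, CH2Cl2, 0 °C) into the enol triflate (2R)-7-(benzyloxy)-2-[4-(benzyloxy)phenyl]-2H-chromen-4-yl trifluoromethanesulfonate F3. Aryllithium 10 is transmetalated with ZnCl2 to chloro[2,4,6-tris(benzyloxy)-3-bromophenyl]zinc F4. Negishi coupling of F3 with F4 (Pd(OAc)2, SPhos, THF, 50 °C) gives 13, because zerovalent palladium inserts into the vinyl triflate far faster than into the di-ortho-alkoxy aryl bromide.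

**Step 10 (hydrogenation).** The alkene is flanked by a twisted 2,6-disubstituted aryl ring and may reduce slowly; the allylic C2–O bond may hydrogenolyse, or facial selectivity may be poor. The fallback sets out from 12 and comes back at 18. Ionic deoxygenation of 12 (Et3SiH, BF3·OEt2, CH2Cl2, –78 °C) delivers hydride axially to the C4 cation on the face of H-2. This gives (2R,4R)-7-(benzyloxy)-2-[4-(benzyloxy)phenyl]-4-[2,4,6-tris(benzyloxy)-3-bromophenyl]-3,4-dihydro-2H-chromene F5; it is done before the ketone is present, since that reagent pair would also reduce an aryl ketone. Bromine–lithium exchange and acylation with 15 (n-BuLi, THF, –78 °C) give 1-{2,4,6-tris(benzyloxy)-3-[(2R,4R)-7-(benzyloxy)-2-[4-(benzyloxy)phenyl]-3,4-dihydro-2H-chromen-4-yl]phenyl}dodecan-1-one F6. Only hydrogenolysis of the benzyl ethers then remains (H2, Pd(OH)2/C, EtOAc/MeOH), giving 18.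

## Further compounds

F1 | step 4 | (E)-1-[4-(benzyloxy)-2-hydroxyphenyl]-3-(dimethylamino)prop-2-en-1-one | CN(C)/C=C/C(=O)c1ccc(OCc2ccccc2)cc1O
F2 | step 4 | 7-(benzyloxy)-4H-chromen-4-one | O=c1ccoc2cc(OCc3ccccc3)ccc12
F3 | step 6 | (2R)-7-(benzyloxy)-2-[4-(benzyloxy)phenyl]-2H-chromen-4-yl trifluoromethanesulfonate | O=S(=O)(OC1=C[C@H](c2ccc(OCc3ccccc3)cc2)Oc2cc(OCc3ccccc3)ccc21)C(F)(F)F
F4 | step 6 | chloro[2,4,6-tris(benzyloxy)-3-bromophenyl]zinc | Cl[Zn]c1c(OCc2ccccc2)cc(OCc2ccccc2)c(Br)c1OCc1ccccc1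
F5 | step 10 | (2R,4R)-7-(benzyloxy)-2-[4-(benzyloxy)phenyl]-4-[2,4,6-tris(benzyloxy)-3-bromophenyl]-3,4-dihydro-2H-chromene | Brc1c(OCc2ccccc2)cc(OCc2ccccc2)c([C@@H]2C[C@H](c3ccc(OCc4ccccc4)cc3)Oc3cc(OCc4ccccc4)ccc32)c1OCc1ccccc1
F6 | step 10 | 1-{2,4,6-tris(benzyloxy)-3-[(2R,4R)-7-(benzyloxy)-2-[4-(benzyloxy)phenyl]-3,4-dihydro-2H-chromen-4-yl]phenyl}dodecan-1-one | CCCCCCCCCCCC(=O)c1c(OCc2ccccc2)cc(OCc2ccccc2)c([C@@H]2C[C@H](c3ccc(OCc4ccccc4)cc3)Oc3cc(OCc4ccccc4)ccc32)c1OCc1ccccc1
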